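**Plan**

1. Retrosynthesis: the last bond cut joins the methyl-bearing alkene carbon to C2 of the furan ring, giving a benzofuran with a free C2–H and the internal alkyne 7-methoxy-2,2-dimethyl-6-[(2S)-pent-3-yn-2-yl]-2H-chromene. Earlier cuts are the aryl–CH bond at the stereocenter, the pyran ring (O1–C2, C4–C4a) and the furan ring (O1–C2, C3–C3a).
2. Feature used: the furan C2–H is the one C–H next to the ring oxygen (most acidic, first to be metalated). In the target the vinylic H is cis to the benzofuranyl group, and the two alkene ends differ sharply in size (CH3 against 1-arylethyl). One syn C–H addition across the alkyne therefore joins the halves, fixes the E geometry and places the methyl group, with no handle on either partner.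
3. Forward, chromene half: pyran ring by a propargyl ether Claisen cascade on 4-bromo-3-methoxyphenol, Br to B(OH)2, stereoconvergent nickel/pybox arylation of a racemic silylated propargylic bromide, C-desilylation, C-methylation.
4. Forward, benzofuran half: iodination of 2,4-dihydroxyacetophenone, Sonogashira coupling, fluoride-induced 5-endo-dig closure of the furan ring, O-silylation as a temporary helper for the nickel step.
5. Union by nickel-catalysed hydroheteroarylation of the alkyne, then removal of the silyl ether.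
6. Stereochemistry: the single stereocenter is set under catalyst control in the arylation step and is not touched afterwards; the E alkene follows from the syn addition.

Key step: step 12

Assumption: both antipodes of the indanyl-pybox ligand are commercial, and the one whose catalyst gives (R)-13 is used; the sense of induction belongs to the catalyst and is to be fixed in a pilot run (chiral HPLC and correlation) before material is carried on.

**Route**

Step 1
Reactants: 1 4-bromo-3-methoxyphenol; 2 3-chloro-3-methylbut-1-yne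
Product: 3 1-bromo-2-methoxy-4-[(2-methylbut-3-yn-2-yl)oxy]benzene
Conditions: DBU, CuCl2·2H2O (cat.), MeCN, 0 °C to rt
Reagents that add atoms: none
Why: Copper-catalysed O-alkylation of a phenoxide with a tertiary propargylic chloride is the standard entry to aryl 1,1-dimethylpropargyl ethers, and the aryl bromide and methyl ether are inert.

Step 2
Reactants: 3 1-bromo-2-methoxy-4-[(2-methylbut-3-yn-2-yl)oxy]benzene
Product: 6 6-bromo-7-methoxy-2,2-dimethyl-2H-chromene, via ortho-allenylphenol 4 (not isolated), via ortho-quinone methide 5 (not isolated)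
Conditions: PhNEt2, 185 °C
Reagents that add atoms: none
Why: Aromatic propargyl Claisen rearrangement to the free ortho carbon para to the methoxy group, tautomerisation, [1,5]-hydrogen shift and oxa-six-electron electrocyclisation should give the 2,2-dimethyl-2H-chromene, the other ortho carbon being hindered between two oxygen substituents.

Step 3
Reactants: 6 6-bromo-7-methoxy-2,2-dimethyl-2H-chromene
Product: 9 (7-methoxy-2,2-dimethyl-2H-chromen-6-yl)boronic acid, via aryllithium 7 (not isolated), via lithium arylborate 8 (not isolated)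
Conditions: n-BuLi, THF, −78 °C; B(OiPr)3, −78 °C to rt; aq. NH4Cl, then 1 M HCl (brief)
Reagents that add atoms: triisopropyl borate, CC(C)OB(OC(C)C)OC(C)C; water, O
Why: Bromine–lithium exchange at −78 °C is faster than any addition to the chromene alkene, and borate trapping followed by hydrolysis is the standard boronic acid synthesis.

Step 4
Reactants: 10 racemic 4-(trimethylsilyl)but-3-yn-2-ol
Product: 11 racemic (3-bromobut-1-yn-1-yl)trimethylsilane
Conditions: CBr4, PPh3, CH2Cl2, 0 °C
Reagents that add atoms: carbon tetrabromide, BrC(Br)(Br)Br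
Why: Appel bromination of a secondary propargylic alcohol, with the silyl group disfavouring allenyl bromide formation; the racemic product is what the next step needs.

Step 5
Reactants: 9 (7-methoxy-2,2-dimethyl-2H-chromen-6-yl)boronic acid; 11 racemic (3-bromobut-1-yn-1-yl)trimethylsilane
Product: 13 trimethyl[(3R)-3-(7-methoxy-2,2-dimethyl-2H-chromen-6-yl)but-1-yn-1-yl]silane, via arylethylzinc 12 (not isolated)
Conditions: Et2Zn, toluene, 60 °C; then 11, NiCl2·glyme (3 mol %), enantiopure indanyl-pybox [2,6-bis(3a,8a-dihydro-8H-indeno[1,2-d]oxazol-2-yl)pyridine, antipode as in the assumption] (4 mol %), glyme, −20 °C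
Reagents that add atoms: none
Why: Boron-to-zinc exchange gives the arylethylzinc for a stereoconvergent Negishi arylation in which both enantiomers of 11 give the same propargylic radical and the chiral aryl–nickel–pybox complex sets the new benzylic stereocenter (catalyst control), while the silyl group keeps bond formation at the propargylic terminus.

Step 6
Reactants: 13 trimethyl[(3R)-3-(7-methoxy-2,2-dimethyl-2H-chromen-6-yl)but-1-yn-1-yl]silane
Product: 14 6-[(2S)-but-3-yn-2-yl]-7-methoxy-2,2-dimethyl-2H-chromene
Conditions: K2CO3, MeOH, rt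
Reagents that add atoms: none
Why: Methanolysis of the alkynyl C–Si bond under mild carbonate conditions leaves the benzylic propargylic C–H alone, so the configuration is kept (the descriptor changes from R to S only because silicon leaves the priority sequence).

Step 7
Reactants: 14 6-[(2S)-but-3-yn-2-yl]-7-methoxy-2,2-dimethyl-2H-chromene
Product: 16 7-methoxy-2,2-dimethyl-6-[(2S)-pent-3-yn-2-yl]-2H-chromene, via lithium acetylide 15 (not isolated)
Conditions: n-BuLi, THF, −78 °C; MeI, −78 °C to rt
Reagents that add atoms: iodomethane, CI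
Why: Selective deprotonation of the terminal alkyne at −78 °C and SN2 methylation of the acetylide should leave the far less acidic benzylic C–H, and so the stereocenter, untouched.

Step 8
Reactants: 17 1-(2,4-dihydroxyphenyl)ethanone
Product: 18 1-(2,4-dihydroxy-5-iodophenyl)ethanone
Conditions: ICl (1.0 equiv), AcOH, rt
Reagents that add atoms: iodine monochloride, ClI
Why: Electrophilic aromatic iodination under acidic conditions should go to C5, ortho to the free 4-hydroxyl and para to the hydrogen-bonded 2-hydroxyl, the less hindered of the two activated positions.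

Step 9
Reactants: 18 1-(2,4-dihydroxy-5-iodophenyl)ethanone
Product: 19 1-{2,4-dihydroxy-5-[(trimethylsilyl)ethynyl]phenyl}ethanone
Conditions: ethynyltrimethylsilane, Pd(PPh3)2Cl2 (2 mol %), CuI (4 mol %), Et3N, THF, rt
Reagents that add atoms: ethynyltrimethylsilane, C#C[Si](C)(C)C
Why: Sonogashira coupling of an aryl iodide proceeds at room temperature with free phenols present, and the silyl cap holds back premature cyclisation.

Step 10
Reactants: 19 1-{2,4-dihydroxy-5-[(trimethylsilyl)ethynyl]phenyl}ethanone
Product: 21 1-(6-hydroxy-1-benzofuran-5-yl)ethanone, via terminal alkyne 20 (not isolated)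
Conditions: TBAF, THF, 65 °C; aq. NH4Cl
Reagents that add atoms: none
Why: Fluoride removes the alkynyl silyl group and the phenoxide of the only hydroxyl ortho to the alkyne closes the furan ring by 5-endo-dig hydroalkoxylation.

Step 11
Reactants: 21 1-(6-hydroxy-1-benzofuran-5-yl)ethanone
Product: 22 1-{6-[(tert-butyldimethylsilyl)oxy]-1-benzofuran-5-yl}ethanone
Conditions: TBSCl, imidazole, DMF, rt
Reagents that add atoms: tert-butyldimethylsilyl chloride, CC(C)(C)[Si](C)(C)Cl
Why: Standard silylation of the phenol removes the acidic O–H that would quench the low-valent nickel catalyst in the next step.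

Step 12
Reactants: 16 7-methoxy-2,2-dimethyl-6-[(2S)-pent-3-yn-2-yl]-2H-chromene; 22 1-{6-[(tert-butyldimethylsilyl)oxy]-1-benzofuran-5-yl}ethanone
Product: 23 1-{6-[(tert-butyldimethylsilyl)oxy]-2-[(2E,4S)-4-(7-methoxy-2,2-dimethyl-2H-chromen-6-yl)pent-2-en-2-yl]-1-benzofuran-5-yl}ethanone
Conditions: Ni(cod)2 (10 mol %), PCyp3 (tricyclopentylphosphine, 10 mol %), toluene, 35 °C
Reagents that add atoms: none
Why: Zerovalent nickel with the electron-rich phosphine binds the alkyne of 16, the furan C2–H of 22 is transferred to the alkyne carbon carrying the bulky 1-arylethyl group (oxidative addition and hydronickelation, or concerted ligand-to-ligand hydrogen transfer), and the alkenyl(benzofuran-2-yl)nickel, with nickel on the methyl-bearing carbon, forms the alkenyl–furan bond by C–C reductive elimination. The closest known reaction type is the nickel/trialkylphosphine-catalysed cis-hydroheteroarylation of internal alkynes with benzofurans and related heteroarenes that have an acidic C–H next to the heteroatom. No ring is closed and no new stereocenter is formed; the stereocenter of 16 is a spectator because the step uses no base and passes through no allyl or propargyl metal species. Syn delivery of H and benzofuranyl to one face of the alkyne gives the E alkene, with the vinylic H cis to the benzofuran. The regioselectivity needed (heteroaryl on the methyl-bearing carbon) is secured by the size difference between methyl and the branched 1-arylethyl group, which puts nickel and then the heteroaryl at the less hindered terminus. Chemoselectivity over the chromene C3=C4 double bond rests on the much faster binding and insertion of an alkyne than of a cis-disubstituted alkene next to a quaternary carbon, and the silyl ether keeps the phenol from protonating the catalyst.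

Step 13
Reactants: 23 1-{6-[(tert-butyldimethylsilyl)oxy]-2-[(2E,4S)-4-(7-methoxy-2,2-dimethyl-2H-chromen-6-yl)pent-2-en-2-yl]-1-benzofuran-5-yl}ethanone
Product: 24 1-{6-hydroxy-2-[(2E,4S)-4-(7-methoxy-2,2-dimethyl-2H-chromen-6-yl)pent-2-en-2-yl]-1-benzofuran-5-yl}ethanone
Conditions: TBAF, AcOH, THF, 0 °C
Reagents that add atoms: none
Why: Fluoride cleaves the aryl silyl ether, and the acetic acid buffer protects the allylic and benzylic stereocenter and the alkene position from base.

**Compound list**

1 | 4-bromo-3-methoxyphenol | COc1cc(O)ccc1Br | starting material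
2 | 3-chloro-3-methylbut-1-yne | C#CC(C)(C)Cl | starting material
3 | 1-bromo-2-methoxy-4-[(2-methylbut-3-yn-2-yl)oxy]benzene | COc1cc(OC(C)(C)C#C)ccc1Br | intermediate
4 | 4-bromo-5-methoxy-2-(3-methylbuta-1,2-dien-1-yl)phenol (ortho-allenylphenol) | COc1cc(O)c(C=C=C(C)C)cc1Br | intermediate (not isolated)
5 | 4-bromo-3-methoxy-6-(3-methylbut-2-en-1-ylidene)cyclohexa-2,4-dien-1-one (ortho-quinone methide) | O=C1C=C(OC)C(Br)=CC1=CC=C(C)C | intermediate (not isolated)
6 | 6-bromo-7-methoxy-2,2-dimethyl-2H-chromene | COc1cc2c(cc1Br)C=CC(C)(C)O2 | intermediate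
7 | (7-methoxy-2,2-dimethyl-2H-chromen-6-yl)lithium | COc1cc2c(cc1[Li])C=CC(C)(C)O2 | intermediate (not isolated)
8 | lithium triisopropoxy(7-methoxy-2,2-dimethyl-2H-chromen-6-yl)borate | COc1cc2c(cc1[B-](OC(C)C)(OC(C)C)OC(C)C)C=CC(C)(C)O2.[Li+] | intermediate (not isolated)
9 | (7-methoxy-2,2-dimethyl-2H-chromen-6-yl)boronic acid | COc1cc2c(cc1B(O)O)C=CC(C)(C)O2 | intermediate
10 | racemic 4-(trimethylsilyl)but-3-yn-2-ol | CC(O)C#C[Si](C)(C)C | starting material
11 | racemic (3-bromobut-1-yn-1-yl)trimethylsilane | CC(Br)C#C[Si](C)(C)C | intermediate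
12 | ethyl(7-methoxy-2,2-dimethyl-2H-chromen-6-yl)zinc | COc1cc2c(cc1[Zn]CC)C=CC(C)(C)O2 | intermediate (not isolated)
13 | trimethyl[(3R)-3-(7-methoxy-2,2-dimethyl-2H-chromen-6-yl)but-1-yn-1-yl]silane | COc1cc2c(cc1[C@@H](C)C#C[Si](C)(C)C)C=CC(C)(C)O2 | intermediate
14 | 6-[(2S)-but-3-yn-2-yl]-7-methoxy-2,2-dimethyl-2H-chromene | COc1cc2c(cc1[C@@H](C)C#C)C=CC(C)(C)O2 | intermediate
15 | [(3S)-3-(7-methoxy-2,2-dimethyl-2H-chromen-6-yl)but-1-yn-1-yl]lithium | COc1cc2c(cc1[C@@H](C)C#C[Li])C=CC(C)(C)O2 | intermediate (not isolated)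
16 | 7-methoxy-2,2-dimethyl-6-[(2S)-pent-3-yn-2-yl]-2H-chromene | COc1cc2c(cc1[C@@H](C)C#CC)C=CC(C)(C)O2 | intermediate
17 | 1-(2,4-dihydroxyphenyl)ethanone | CC(=O)c1ccc(O)cc1O | starting material
18 | 1-(2,4-dihydroxy-5-iodophenyl)ethanone | CC(=O)c1cc(I)c(O)cc1O | intermediate
19 | 1-{2,4-dihydroxy-5-[(trimethylsilyl)ethynyl]phenyl}ethanone | CC(=O)c1cc(C#C[Si](C)(C)C)c(O)cc1O | intermediate
20 | 1-(5-ethynyl-2,4-dihydroxyphenyl)ethanone | CC(=O)c1cc(C#C)c(O)cc1O | intermediate (not isolated)
21 | 1-(6-hydroxy-1-benzofuran-5-yl)ethanone | CC(=O)c1cc2ccoc2cc1O | intermediate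
22 | 1-{6-[(tert-butyldimethylsilyl)oxy]-1-benzofuran-5-yl}ethanone | CC(=O)c1cc2ccoc2cc1O[Si](C)(C)C(C)(C)C | intermediate
23 | 1-{6-[(tert-butyldimethylsilyl)oxy]-2-[(2E,4S)-4-(7-methoxy-2,2-dimethyl-2H-chromen-6-yl)pent-2-en-2-yl]-1-benzofuran-5-yl}ethanone | COc1cc2c(cc1[C@@H](C)/C=C(\C)c1cc3cc(C(C)=O)c(O[Si](C)(C)C(C)(C)C)cc3o1)C=CC(C)(C)O2 | intermediate
24 | 1-{6-hydroxy-2-[(2E,4S)-4-(7-methoxy-2,2-dimethyl-2H-chromen-6-yl)pent-2-en-2-yl]-1-benzofuran-5-yl}ethanone | COc1cc2c(cc1[C@@H](C)/C=C(\C)c1cc3cc(C(C)=O)c(O)cc3o1)C=CC(C)(C)O2 | target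

**Step count and risks**

Total steps: 13. Longest linear sequence: 8 (steps 1, 2, 3, 5, 6, 7, 12, 13).

Steps most likely to fail:

1. Step 12. The catalyst may be held back by the aryl ketone or drawn into alkyne oligomerisation, or hydrogen transfer may go to the wrong alkyne carbon, so that the C–H addition stalls or gives regioisomers. The fallback sets out from 16 and 22 and comes back at 23. Hydrozirconation of 16 with Cp2Zr(H)Cl (THF, rt; syn addition, zirconium on the methyl-bearing carbon) and iodinolysis with I2 should give 6-[(2S,3E)-4-iodopent-3-en-2-yl]-7-methoxy-2,2-dimethyl-2H-chromene F1. Iridium-catalysed C–H borylation of 22 at furan C2 ([Ir(OMe)(cod)]2, 4,4'-di-tert-butyl-2,2'-bipyridine, B2pin2, THF, 60 °C) should give 1-{6-[(tert-butyldimethylsilyl)oxy]-2-(4,4,5,5-tetramethyl-1,3,2-dioxaborolan-2-yl)-1-benzofuran-5-yl}ethanone F2. Suzuki–Miyaura coupling of F1 with F2 (Pd(dppf)Cl2, K3PO4, THF/H2O, 50 °C) should then give 23 with retention of the alkene geometry.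

2. Step 5. Transmetalation of the ortho-methoxy arylzinc may be slow, and the enantioselectivity may erode or the sense of induction may not be the one wanted. The fallback sets out from 9 and comes back at 16, with the stereocenter set by an oxazolidinone auxiliary.
   - Palladium-catalysed coupling of 9 with ethyl bromoacetate (Pd(OAc)2, P(1-naphthyl)3, K3PO4, THF/H2O, rt) should give ethyl (7-methoxy-2,2-dimethyl-2H-chromen-6-yl)acetate F3.
   - LiOH (THF/H2O) should give (7-methoxy-2,2-dimethyl-2H-chromen-6-yl)acetic acid F4.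
   - Activation with pivaloyl chloride/Et3N and acylation of lithiated (R)-4-benzyl-1,3-oxazolidin-2-one should give (4R)-4-benzyl-3-[(7-methoxy-2,2-dimethyl-2H-chromen-6-yl)acetyl]-1,3-oxazolidin-2-one F5.
   - NaHMDS (THF, −78 °C) then MeI should give (4R)-4-benzyl-3-[(2R)-2-(7-methoxy-2,2-dimethyl-2H-chromen-6-yl)propanoyl]-1,3-oxazolidin-2-one F6, the methyl group entering the chelated Z-enolate on the face opposite the benzyl group (Evans-type alkylation).
   - LiBH4 (THF, 0 °C) should give (2R)-2-(7-methoxy-2,2-dimethyl-2H-chromen-6-yl)propan-1-ol F7 and free the auxiliary.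
   - Dess–Martin periodinane (NaHCO3, CH2Cl2, 0 °C) should give (2R)-2-(7-methoxy-2,2-dimethyl-2H-chromen-6-yl)propanal F8, used at once.
   - CBr4/PPh3 (CH2Cl2, 0 °C) should give 6-[(2S)-4,4-dibromobut-3-en-2-yl]-7-methoxy-2,2-dimethyl-2H-chromene F9.
   - n-BuLi (2 equiv, THF, −78 °C) followed by MeI (Corey–Fuchs sequence with methyl quench) should give 16.

3. Step 2. The sigmatropic shift may go in part to the ortho carbon between the two oxygen substituents, or the bromoarene may degrade at the temperature needed. The fallback sets out from 1 and comes back at 6, building the ring at the saturated level. Friedel–Crafts acylation and oxa-Michael closure of 1 with 3-methylbut-2-enoic acid in P2O5/MeSO3H (70 °C), directed ortho to the hydroxyl and para to the methoxy group, should give 6-bromo-7-methoxy-2,2-dimethyl-2,3-dihydro-4H-chromen-4-one F10. NaBH4 (MeOH, 0 °C) should give racemic 6-bromo-7-methoxy-2,2-dimethyl-3,4-dihydro-2H-chromen-4-ol F11. Acid-catalysed dehydration (p-TsOH cat., toluene, 80 °C) should give 6.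

**Further compounds**

F1 | step 12 | 6-[(2S,3E)-4-iodopent-3-en-2-yl]-7-methoxy-2,2-dimethyl-2H-chromene | COc1cc2c(cc1[C@@H](C)/C=C(\C)I)C=CC(C)(C)O2
F2 | step 12 | 1-{6-[(tert-butyldimethylsilyl)oxy]-2-(4,4,5,5-tetramethyl-1,3,2-dioxaborolan-2-yl)-1-benzofuran-5-yl}ethanone | CC(=O)c1cc2cc(B3OC(C)(C)C(C)(C)O3)oc2cc1O[Si](C)(C)C(C)(C)C
F3 | step 5 | ethyl (7-methoxy-2,2-dimethyl-2H-chromen-6-yl)acetate | COc1cc2c(cc1CC(=O)OCC)C=CC(C)(C)O2
F4 | step 5 | (7-methoxy-2,2-dimethyl-2H-chromen-6-yl)acetic acid | COc1cc2c(cc1CC(=O)O)C=CC(C)(C)O2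
F5 | step 5 | (4R)-4-benzyl-3-[(7-methoxy-2,2-dimethyl-2H-chromen-6-yl)acetyl]-1,3-oxazolidin-2-one | COc1cc2c(cc1CC(=O)N1C(=O)OC[C@H]1Cc1ccccc1)C=CC(C)(C)O2
F6 | step 5 | (4R)-4-benzyl-3-[(2R)-2-(7-methoxy-2,2-dimethyl-2H-chromen-6-yl)propanoyl]-1,3-oxazolidin-2-one | COc1cc2c(cc1[C@@H](C)C(=O)N1C(=O)OC[C@H]1Cc1ccccc1)C=CC(C)(C)O2
F7 | step 5 | (2R)-2-(7-methoxy-2,2-dimethyl-2H-chromen-6-yl)propan-1-ol | COc1cc2c(cc1[C@@H](C)CO)C=CC(C)(C)O2
F8 | step 5 | (2R)-2-(7-methoxy-2,2-dimethyl-2H-chromen-6-yl)propanal | COc1cc2c(cc1[C@@H](C)C=O)C=CC(C)(C)O2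
F9 | step 5 | 6-[(2S)-4,4-dibromobut-3-en-2-yl]-7-methoxy-2,2-dimethyl-2H-chromene | COc1cc2c(cc1[C@@H](C)C=C(Br)Br)C=CC(C)(C)O2
F10 | step 2 | 6-bromo-7-methoxy-2,2-dimethyl-2,3-dihydro-4H-chromen-4-one | COc1cc2c(cc1Br)C(=O)CC(C)(C)O2
F11 | step 2 | racemic 6-bromo-7-methoxy-2,2-dimethyl-3,4-dihydro-2H-chromen-4-ol | COc1cc2c(cc1Br)C(O)CC(C)(C)O2
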